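The constants of these flasks are not given, so we read them from the earlier runs, zeta and beta, and ask what fraction of the free monomer charged reaches chains.

all flasks: initiator 0.5 mol%
- zeta: free monomer 0.048 M; protic impurity 0.075 M; run made earlier
- beta: free monomer 0.19 M; protic impurity 0.075 M; run made earlier
- birch: free monomer 0.25 M; protic impurity 0.0750 M; time 30 min
- cedar: free monomer 0.060 M; protic impurity 0.0750 M; time 30 min

- zeta (time / min: monomer in chains / %, free monomer / %): 5.00: 2.5, 0.2; 10.0: 2.2, 0; 15.0: 2.0, 0; 20.0: 2.2, 0; 25.0: 2.1, 0; 30.0: 1.9, 0
- beta (time / min: monomer in chains / %, free monomer / %): 2.50: 23.6, 37.4; 4.00: 33.5, 27.3; 6.00: 41.6, 19.4; 10.0: 50.6, 9.8; 20.0: 57.5, 2.5; 30.0: 59.7, 0.2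

(readings scatter by 0.3 percentage points)

- the average divides the monomer in chains by the number of chains, living and dead together; two radicals that join make one chain
- the earlier runs were read with a standard deviation of 0.3 percentage points
- the earlier runs do not show the number of chains; that part of a forecast is a guess

- which of the two ends with the longer chains by the average number of monomer units in a chain (living and dead chains, two that joined counted as one) ("neither" if they lie within 10%) (birch / cedar / neither)
- average number of monomer units in a chain (living and dead chains, two that joined counted as one) at the end, birch
- average number of monomer units in a chain (living and dead chains, two that joined counted as one) at the end, cedar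

In beta, chains plus free monomer read 61.0% at 2.50 min and 59.9% at 30.0 min, so the loss comes early and then stands. Counting agrees: if each protic impurity takes one monomer, beta keeps 60.5%. For birch, one minus impurity over monomer gives 70.0%, and this surplus share, the fraction of charged free monomer that outlasts the protic impurity at one monomer each, is what we carry. A second way uses readings instead of charges: beta lost 0.0762 M of monomer, which on birch's charge leaves 69.5%. The two agree, and beta's late decay constant, 0.137 min⁻¹, leaves 1.66% of birch's surplus free at 30 min, so we expect that surplus in chains.

For cedar the ways part. The count gives −25.0%, a negative share, and for zeta −56.2%, yet zeta reads 2.2% in chains, so the count cheats where free monomer is the limiting reagent. The loss is a race between protic impurity and growth, and the protic impurity runs down during it, so no single constant holds; if growth in zeta ran at beta's late constant, zeta's reading puts the loss of free monomer near 6.21 min⁻¹ as a rough average, faster than growth. We therefore give cedar a share like zeta's. If each charged initiator made one chain, which the runs do not show, birch reaches 140 units and cedar 4.40; we commit to birch.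

The forecast says birch, with 190 for birch and 8 for cedar: “Chain count is a guess”. The flask gives birch, with 172 for birch and 31.3 for cedar.

    initiator → 2 initiating radical (k = 9.10 × 10⁻⁴ s⁻¹)
    free monomer + initiating radical → growing radical + monomer in chains (k = 1.80 × 10⁶ M⁻¹ s⁻¹)
    free monomer + growing radical → monomer in chains + growing radical, rate k3*[growing radical]*[free monomer] (k = 20000 M⁻¹ s⁻¹)
    2 growing radical → dead chain (k = 3.00 × 10⁷ M⁻¹ s⁻¹)
    protic impurity + free monomer → quenched substrate (k = 1.70 M⁻¹ s⁻¹)
    monomer in chains → over-reaction product (k = 4.30 × 10⁻⁶ s⁻¹)

Birch ends with 69.1% in chains against its surplus share of 70.0%, and cedar with 2.92%. The neighbouring flask is birch charged with 0.19 M of protic impurity, so its surplus share is 24.0%, and it ends with 23.8% in chains. Its dead chains stand at 0.00101 M, as in birch at 0.00101 M, so we scale birch's length by the two surplus shares and get 59.0. The neighbour's simulated length is 59.0.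

The data were computed on assumed constants, and the scatter is random.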